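**Plan**

- Numbering follows chroman-2-one (O1, C2, C3, C4, C4a, C5–C8, C8a). Ring A is the benzo ring and ring B the lactone.
- Enabling feature: ring A is a resorcinol with oxygen on C7 and C8a, hydrogen on C6 and C8, and two neighbouring carbon substituents on C4a and C5. This is the pattern left when a 4-alkyl-3-alkenylcyclobutenone is annulated with a terminal siloxyalkyne.
- Cuts, in order: the three O–Si bonds; O1–C2 (ring B) with C8–C8a, C6–C7 and C4a–C8a (ring A); the C5–styryl bond; C5–C6 and C4a–C8a of the four-membered ring (ketene plus ethoxyacetylene). This ends at a 3-arylglutaric half-ester.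
- Forward: arylglutaric anhydride, half-ester, ethoxycyclobutenone, styrylcyclobutenone, then ring A and ring B in one flask, then global desilylation.
- Stereochemistry: C4 is the only stereocentre. It is set by quinine-mediated methanolysis of the prochiral anhydride and is a spectator afterwards. The E alkene comes from a Takai olefination.

Key step: step 13

Assumption: quinine is taken to open the 3-arylglutaric anhydride in the same spatial sense as it opens 3-alkylglutaric anhydrides, which corresponds to the (R)-half-ester; if chemical correlation shows the opposite sense, quinidine replaces quinine and nothing else changes.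

**Step 1**
Reactants: 1 vanillin; 2 ethyl acetoacetate (2 equiv)
Product: 3 diethyl 2,4-diacetyl-3-(4-hydroxy-3-methoxyphenyl)pentanedioate (diastereomer mixture)
Conditions: piperidine (cat.), EtOH, rt
Reagents that add atoms: none
Why: Knoevenagel condensation followed by Michael addition of a second acetoacetate is the classical entry to 3-arylglutarates and tolerates the free phenol; the stereocentres formed are erased in step 2.

**Step 2**
Reactants: 3 diethyl 2,4-diacetyl-3-(4-hydroxy-3-methoxyphenyl)pentanedioate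
Product: 4 3-(4-hydroxy-3-methoxyphenyl)pentanedioic acid
Conditions: KOH (50% aq), EtOH, reflux, N2; then conc. HCl, 0 °C
Reagents that add atoms: potassium hydroxide, [K+].[OH-]
Why: Hot concentrated hydroxide effects a double retro-Claisen deacetylation together with saponification to give the prochiral diacid, and the phenol is carried free here because no silyl ether would survive these conditions.

**Step 3**
Reactants: 4 3-(4-hydroxy-3-methoxyphenyl)pentanedioic acid
Product: 6 3-[3-methoxy-4-(triisopropylsilyloxy)phenyl]pentanedioic acid, via tris(triisopropylsilyl) derivative 5 (not isolated)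
Conditions: TIPSCl (3.3 equiv), imidazole, DMF, rt; then AcOH–THF–H2O (3:1:1), 40 °C
Reagents that add atoms: triisopropylsilyl chloride, CC(C)[Si](Cl)(C(C)C)C(C)C
Why: Exhaustive silylation followed by mild acid hydrolysis uses the much greater lability of silyl esters compared with aryl triisopropylsilyl ethers, which resist acid.

**Step 4**
Reactants: 6 3-[3-methoxy-4-(triisopropylsilyloxy)phenyl]pentanedioic acid
Product: 7 4-[3-methoxy-4-(triisopropylsilyloxy)phenyl]oxane-2,6-dione
Conditions: Ac2O (3 equiv), toluene, 90 °C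
Reagents that add atoms: none
Why: Dehydrative cyclisation of a glutaric acid with acetic anhydride closes the six-membered prochiral anhydride and leaves the aryl silyl ether untouched.

**Step 5**
Reactants: 7 4-[3-methoxy-4-(triisopropylsilyloxy)phenyl]oxane-2,6-dione
Product: 8 (3R)-5-methoxy-3-[3-methoxy-4-(triisopropylsilyloxy)phenyl]-5-oxopentanoic acid
Conditions: quinine (1.1 equiv), MeOH (3 equiv), toluene, –50 °C; 1 M HCl wash
Reagents that add atoms: methanol, CO
Why: In this cinchona-alkaloid-mediated desymmetrising alcoholysis the quinuclidine nitrogen acts as a chiral general base that delivers methanol to one of the two enantiotopic carbonyl groups, which turns prochiral C3 into the (R)-stereocentre (future C4), and the optical purity can be raised if needed by recrystallising the 1-phenylethylammonium salt of 8.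

**Step 6**
Reactants: 8 (3R)-5-methoxy-3-[3-methoxy-4-(triisopropylsilyloxy)phenyl]-5-oxopentanoic acid
Product: 9 methyl (3S)-5-chloro-3-[3-methoxy-4-(triisopropylsilyloxy)phenyl]-5-oxopentanoate
Conditions: (COCl)2 (1.2 equiv), DMF (cat.), CH2Cl2, 0 °C → rt; concentrate cold, use crude
Reagents that add atoms: oxalyl chloride, ClC(=O)C(=O)Cl
Why: Vilsmeier-type chlorination spares ester and silyl ether, and the chloride is neither heated nor distilled because ester/acyl chloride interchange through a cyclic acyloxonium ion would racemise it (the descriptor changes to S only through CIP priorities).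

**Step 7**
Reactants: 9 methyl (3S)-5-chloro-3-[3-methoxy-4-(triisopropylsilyloxy)phenyl]-5-oxopentanoate; 10 ethoxyacetylene (3 equiv)
Product: 12 methyl (3S)-3-(2-ethoxy-4-oxocyclobut-2-en-1-yl)-3-[3-methoxy-4-(triisopropylsilyloxy)phenyl]propanoate (both ring epimers), via ketene 11 (not isolated)
Conditions: Et3N (1.2 equiv, slow addition), Et2O, 0 °C → rt
Reagents that add atoms: none
Why: Dehydrochlorination gives a monoalkylketene that excess ethoxyacetylene captures in a regiospecific ketene–alkyne [2+2] cycloaddition (alkyne CH carbon to ketene carbonyl carbon), and the uncontrolled ring stereocentre does not matter because it becomes aromatic C4a.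

**Step 8**
Reactants: 1 vanillin
Product: 13 3-methoxy-4-(triisopropylsilyloxy)benzaldehyde
Conditions: TIPSCl, imidazole, DMF, rt
Reagents that add atoms: triisopropylsilyl chloride, CC(C)[Si](Cl)(C(C)C)C(C)C
Why: Standard imidazole-promoted silylation of a phenol gives a base-tolerant ether that matches the other two silyl groups for a single final deprotection.

**Step 9**
Reactants: 13 3-methoxy-4-(triisopropylsilyloxy)benzaldehyde
Product: 14 (E)-[4-(2-iodoethenyl)-2-methoxyphenoxy]triisopropylsilane
Conditions: CrCl2 (6 equiv), CHI3 (2 equiv), THF, 0 °C → rt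
Reagents that add atoms: iodoform, IC(I)I
Why: In the Takai olefination the gem-dichromium reagent formed from CHI3 and divalent chromium adds to the aldehyde and eliminates to give the E-alkenyl iodide, a preference that is strong for aromatic aldehydes.

**Step 10**
Reactants: 14 (E)-[4-(2-iodoethenyl)-2-methoxyphenoxy]triisopropylsilane; 12 methyl (3S)-3-(2-ethoxy-4-oxocyclobut-2-en-1-yl)-3-[3-methoxy-4-(triisopropylsilyloxy)phenyl]propanoate
Product: 18 methyl (3S)-3-[3-methoxy-4-(triisopropylsilyloxy)phenyl]-3-{2-oxo-4-[(E)-2-[3-methoxy-4-(triisopropylsilyloxy)phenyl]ethenyl]cyclobut-3-en-1-yl}propanoate (both ring epimers), via alkenyllithium 15 (not isolated), via alkenylcerium dichloride 16 (not isolated), via tertiary carbinol 17 (not isolated)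
Conditions: 14, t-BuLi (2 equiv), Et2O, –78 °C; CeCl3 (anhydrous), THF, –78 °C; 12, –78 °C; then 1 M HCl, THF, 0 °C → rt
Reagents that add atoms: water (oxygen of the new carbonyl group), O
Why: Iodine–lithium exchange retains the alkene geometry, the weakly basic organocerium reagent adds 1,2 to the strained vinylogous-ester carbonyl in preference to the methyl ester, and acid then ionises the carbinol and hydrolyses the enol ether (Stork–Danheiser 1,3-carbonyl transposition), which places the styryl group on C3 next to the side-chain-bearing C4 of the cyclobutenone.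

**Step 11**
Reactants: 19 (trimethylsilyl)acetylene
Product: 22 1-(triisopropylsiloxy)-2-(trimethylsilyl)acetylene, via lithium acetylide 20 (not isolated), via lithium ynolate 21 (not isolated)
Conditions: n-BuLi, THF, –78 °C; LiOOt-Bu [from t-BuOOH (decane) and LiN(SiMe3)2, THF, –78 °C], –78 → 0 °C; TIPSOTf, –78 → 0 °C
Reagents that add atoms: tert-butyl hydroperoxide, CC(C)(C)OO; triisopropylsilyl triflate, CC(C)[Si](OS(=O)(=O)C(F)(F)F)(C(C)C)C(C)C
Why: Oxidation of a lithium acetylide by lithium tert-butyl peroxide is an established ynolate synthesis, and the bulky silyl triflate traps ynolates on oxygen and not on carbon.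

**Step 12**
Reactants: 22 1-(triisopropylsiloxy)-2-(trimethylsilyl)acetylene
Product: 23 (triisopropylsiloxy)acetylene
Conditions: K2CO3 (0.2 equiv), MeOH, 0 °C; pentane extraction, short-path distillation
Reagents that add atoms: none
Why: Base-catalysed methanolytic protodesilylation removes the unhindered alkynyl SiMe3 group, as is routine for heteroatom-substituted alkynylsilanes, while the hindered O–Si(i-Pr)3 bond and the electron-rich triple bond should resist methoxide.

**Step 13**
Reactants: 18 methyl (3S)-3-[3-methoxy-4-(triisopropylsilyloxy)phenyl]-3-{2-oxo-4-[(E)-2-[3-methoxy-4-(triisopropylsilyloxy)phenyl]ethenyl]cyclobut-3-en-1-yl}propanoate; 23 (triisopropylsiloxy)acetylene (2 equiv)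
Product: 29 (4R)-4-[3-methoxy-4-(triisopropylsilyloxy)phenyl]-5-{(E)-2-[3-methoxy-4-(triisopropylsilyloxy)phenyl]ethenyl}-7-(triisopropylsilyloxy)-3,4-dihydro-2H-chromen-2-one, via vinylketene 24 (not isolated), via siloxycyclobutenone 25 (not isolated), via dienylketene 26 (not isolated), via cyclohexadienone 27 (not isolated), via phenol ester 28 (not isolated)
Conditions: toluene, 80 → 110 °C; evaporate excess 23; camphorsulfonic acid (10 mol %), 4 Å MS, toluene, 60 °C
Reagents that add atoms: none
Why: Heating opens 18 by a conrotatory four-electron electrocyclic reaction, the C4-bearing side chain rotating outward, to vinylketene 24, whose carbonyl carbon (future C8a) is attacked by the nucleophilic CH terminus of 23, so that a [2+2] cycloaddition forms C8–C8a and C6–C7 and gives 25. Reversible opening of 25 gives dienylketene 26, ring A closes by a six-electron disrotatory electrocyclisation that rejoins C4a to C8a (27), and tautomerisation delivers phenol 28; this is the Danheiser benzannulation of a cyclobutenone with a siloxyalkyne. Ring B then closes by acid-catalysed 6-exo-trig acyl substitution of the C8a hydroxyl on the methyl ester (O1–C2), favoured by the ortho relation to C4a and by the buttressing C5 styryl group, while the sieves take up methanol. No stereocentre is created: the epimeric ring carbon of 18 ends as aromatic C4a, and C4 lies outside the reacting π system, outward rotation also keeping its hydrogen out of reach of a [1,5] shift to the ketene. The selectivity needed is regiochemical (oxygen on C7, not C8) and is secured by the polarisation of the siloxyalkyne, and the C5 styryl group is only cross-conjugated with both ketenes, so it offers no rival six-electron closure. Excess 23 should outrun acylation of 28 by 24 and is stripped off before the acid is added, because a protonated siloxyalkyne would itself acylate the phenol.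

**Step 14**
Reactants: 29 (4R)-4-[3-methoxy-4-(triisopropylsilyloxy)phenyl]-5-{(E)-2-[3-methoxy-4-(triisopropylsilyloxy)phenyl]ethenyl}-7-(triisopropylsilyloxy)-3,4-dihydro-2H-chromen-2-one
Product: 30 (4R)-7-hydroxy-4-(4-hydroxy-3-methoxyphenyl)-5-[(E)-2-(4-hydroxy-3-methoxyphenyl)ethenyl]-3,4-dihydro-2H-chromen-2-one
Conditions: HF·pyridine (excess), pyridine, THF, 0 °C → rt
Reagents that add atoms: none
Why: Fluoride-driven cleavage of the three aryl silyl ethers under buffered, weakly acidic conditions avoids the phenoxide or alkoxide base that would open the aryl lactone, and it touches neither the stilbene nor C4.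

**Compound list**

| No. | Name | SMILES | Role |
|---|---|---|---|
| 1 | vanillin | COc1cc(C=O)ccc1O | starting material |
| 2 | ethyl acetoacetate | CCOC(=O)CC(C)=O | starting material |
| 3 | diethyl 2,4-diacetyl-3-(4-hydroxy-3-methoxyphenyl)pentanedioate | CCOC(=O)C(C(C)=O)C(c1ccc(O)c(OC)c1)C(C(C)=O)C(=O)OCC | intermediate |
| 4 | 3-(4-hydroxy-3-methoxyphenyl)pentanedioic acid | COc1cc(C(CC(=O)O)CC(=O)O)ccc1O | intermediate |
| 5 | bis(triisopropylsilyl) 3-[3-methoxy-4-(triisopropylsilyloxy)phenyl]pentanedioate | COc1cc(C(CC(=O)O[Si](C(C)C)(C(C)C)C(C)C)CC(=O)O[Si](C(C)C)(C(C)C)C(C)C)ccc1O[Si](C(C)C)(C(C)C)C(C)C | intermediate |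
| 6 | 3-[3-methoxy-4-(triisopropylsilyloxy)phenyl]pentanedioic acid | COc1cc(C(CC(=O)O)CC(=O)O)ccc1O[Si](C(C)C)(C(C)C)C(C)C | intermediate |
| 7 | 4-[3-methoxy-4-(triisopropylsilyloxy)phenyl]oxane-2,6-dione | COc1cc(C2CC(=O)OC(=O)C2)ccc1O[Si](C(C)C)(C(C)C)C(C)C | intermediate |
| 8 | (3R)-5-methoxy-3-[3-methoxy-4-(triisopropylsilyloxy)phenyl]-5-oxopentanoic acid | COC(=O)C[C@H](c1ccc(O[Si](C(C)C)(C(C)C)C(C)C)c(OC)c1)CC(=O)O | intermediate |
| 9 | methyl (3S)-5-chloro-3-[3-methoxy-4-(triisopropylsilyloxy)phenyl]-5-oxopentanoate | COC(=O)C[C@H](c1ccc(O[Si](C(C)C)(C(C)C)C(C)C)c(OC)c1)CC(=O)Cl | intermediate |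
| 10 | ethoxyacetylene | CCOC#C | starting material |
| 11 | methyl (3S)-3-[3-methoxy-4-(triisopropylsilyloxy)phenyl]-5-oxopent-4-enoate (ketene) | COC(=O)C[C@H](c1ccc(O[Si](C(C)C)(C(C)C)C(C)C)c(OC)c1)C=C=O | intermediate |
| 12 | methyl (3S)-3-(2-ethoxy-4-oxocyclobut-2-en-1-yl)-3-[3-methoxy-4-(triisopropylsilyloxy)phenyl]propanoate, both ring epimers | COC(=O)C[C@H](c1ccc(O[Si](C(C)C)(C(C)C)C(C)C)c(OC)c1)C1C(=O)C=C1OCC | intermediate |
| 13 | 3-methoxy-4-(triisopropylsilyloxy)benzaldehyde | COc1cc(C=O)ccc1O[Si](C(C)C)(C(C)C)C(C)C | intermediate |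
| 14 | (E)-[4-(2-iodoethenyl)-2-methoxyphenoxy]triisopropylsilane | COc1cc(/C=C/I)ccc1O[Si](C(C)C)(C(C)C)C(C)C | intermediate |
| 15 | (E)-2-[3-methoxy-4-(triisopropylsilyloxy)phenyl]ethenyllithium | COc1cc(/C=C/[Li])ccc1O[Si](C(C)C)(C(C)C)C(C)C | intermediate |
| 16 | (E)-2-[3-methoxy-4-(triisopropylsilyloxy)phenyl]ethenylcerium dichloride | COc1cc(/C=C/[Ce](Cl)Cl)ccc1O[Si](C(C)C)(C(C)C)C(C)C | intermediate |
| 17 | methyl (3S)-3-{2-ethoxy-4-hydroxy-4-[(E)-2-[3-methoxy-4-(triisopropylsilyloxy)phenyl]ethenyl]cyclobut-2-en-1-yl}-3-[3-methoxy-4-(triisopropylsilyloxy)phenyl]propanoate, ring diastereomers | COC(=O)C[C@H](c1ccc(O[Si](C(C)C)(C(C)C)C(C)C)c(OC)c1)C1C(OCC)=CC1(O)/C=C/c1ccc(O[Si](C(C)C)(C(C)C)C(C)C)c(OC)c1 | intermediate |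
| 18 | methyl (3S)-3-[3-methoxy-4-(triisopropylsilyloxy)phenyl]-3-{2-oxo-4-[(E)-2-[3-methoxy-4-(triisopropylsilyloxy)phenyl]ethenyl]cyclobut-3-en-1-yl}propanoate, both ring epimers | COC(=O)C[C@H](c1ccc(O[Si](C(C)C)(C(C)C)C(C)C)c(OC)c1)C1C(=O)C=C1/C=C/c1ccc(O[Si](C(C)C)(C(C)C)C(C)C)c(OC)c1 | intermediate |
| 19 | (trimethylsilyl)acetylene | C#C[Si](C)(C)C | starting material |
| 20 | lithium (trimethylsilyl)acetylide | [Li]C#C[Si](C)(C)C | intermediate |
| 21 | lithium 2-(trimethylsilyl)ethynolate | [Li]OC#C[Si](C)(C)C | intermediate |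
| 22 | 1-(triisopropylsiloxy)-2-(trimethylsilyl)acetylene | C[Si](C)(C)C#CO[Si](C(C)C)(C(C)C)C(C)C | intermediate |
| 23 | (triisopropylsiloxy)acetylene | C#CO[Si](C(C)C)(C(C)C)C(C)C | intermediate |
| 24 | vinylketene, methyl (3S,4E,6E)-3,7-bis[3-methoxy-4-(triisopropylsilyloxy)phenyl]-5-(2-oxoethenyl)hepta-4,6-dienoate | COC(=O)C[C@H](c1ccc(O[Si](C(C)C)(C(C)C)C(C)C)c(OC)c1)/C=C(/C=C=O)\C=C\c1ccc(O[Si](C(C)C)(C(C)C)C(C)C)c(OC)c1 | intermediate |
| 25 | methyl (3S,4E,6E)-3,7-bis[3-methoxy-4-(triisopropylsilyloxy)phenyl]-5-[2-oxo-4-(triisopropylsilyloxy)cyclobut-3-en-1-yl]hepta-4,6-dienoate, ring epimers | COC(=O)C[C@H](c1ccc(O[Si](C(C)C)(C(C)C)C(C)C)c(OC)c1)/C=C(/C1C(=O)C=C1O[Si](C(C)C)(C(C)C)C(C)C)\C=C\c1ccc(O[Si](C(C)C)(C(C)C)C(C)C)c(OC)c1 | intermediate |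
| 26 | dienylketene O=C8a=C8H–C7(OSi)=C6H–C5(styryl)=C4aH–C4 with C5 and C8 cis on C6=C7, methyl (3S,4E,6E)-3,7-bis[3-methoxy-4-(triisopropylsilyloxy)phenyl]-5-[(1E)-4-oxo-2-(triisopropylsilyloxy)buta-1,3-dien-1-yl]hepta-4,6-dienoate | COC(=O)C[C@H](c1ccc(O[Si](C(C)C)(C(C)C)C(C)C)c(OC)c1)/C=C(/C=C(\C=C=O)O[Si](C(C)C)(C(C)C)C(C)C)\C=C\c1ccc(O[Si](C(C)C)(C(C)C)C(C)C)c(OC)c1 | intermediate |
| 27 | methyl (3S)-3-[3-methoxy-4-(triisopropylsilyloxy)phenyl]-3-{2-[(E)-2-[3-methoxy-4-(triisopropylsilyloxy)phenyl]ethenyl]-6-oxo-4-(triisopropylsilyloxy)cyclohexa-2,4-dien-1-yl}propanoate | COC(=O)C[C@H](c1ccc(O[Si](C(C)C)(C(C)C)C(C)C)c(OC)c1)C1C(=O)C=C(O[Si](C(C)C)(C(C)C)C(C)C)C=C1/C=C/c1ccc(O[Si](C(C)C)(C(C)C)C(C)C)c(OC)c1 | intermediate |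
| 28 | methyl (3R)-3-{2-hydroxy-6-[(E)-2-[3-methoxy-4-(triisopropylsilyloxy)phenyl]ethenyl]-4-(triisopropylsilyloxy)phenyl}-3-[3-methoxy-4-(triisopropylsilyloxy)phenyl]propanoate | COC(=O)C[C@H](c1ccc(O[Si](C(C)C)(C(C)C)C(C)C)c(OC)c1)c1c(O)cc(O[Si](C(C)C)(C(C)C)C(C)C)cc1/C=C/c1ccc(O[Si](C(C)C)(C(C)C)C(C)C)c(OC)c1 | intermediate |
| 29 | (4R)-4-[3-methoxy-4-(triisopropylsilyloxy)phenyl]-5-{(E)-2-[3-methoxy-4-(triisopropylsilyloxy)phenyl]ethenyl}-7-(triisopropylsilyloxy)-3,4-dihydro-2H-chromen-2-one | COc1cc(/C=C/c2cc(O[Si](C(C)C)(C(C)C)C(C)C)cc3c2[C@@H](c2ccc(O[Si](C(C)C)(C(C)C)C(C)C)c(OC)c2)CC(=O)O3)ccc1O[Si](C(C)C)(C(C)C)C(C)C | intermediate |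
| 30 | (4R)-7-hydroxy-4-(4-hydroxy-3-methoxyphenyl)-5-[(E)-2-(4-hydroxy-3-methoxyphenyl)ethenyl]-3,4-dihydro-2H-chromen-2-one | COc1cc(/C=C/c2cc(O)cc3c2[C@@H](c2ccc(O)c(OC)c2)CC(=O)O3)ccc1O | target |

**Step count**

Total step count: 14.
Longest linear sequence: 10 steps from vanillin (steps 1–7, 10, 13, 14).

**Steps most likely to fail**

**Step 13.** The unsubstituted siloxyalkyne may be lost through thermal silyl migration or oligomerisation before it intercepts the vinylketene. The vinylketene may then self-condense or acylate the nascent phenol. The acid used for lactonisation may also protonate the electron-rich stilbene.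

The fallback sets out from 18 and 22 and returns at 29, and it makes step 12 unnecessary. Cyclobutenone 18 would be heated in toluene with the C-silylated alkyne 22. This alkyne is less volatile and thermally sturdier, and its C–Si bond stabilises the positive charge that develops on the oxygen-bearing carbon, so the regiochemistry is reinforced.

The same cascade should give the C8-silylated phenol ester F1. This would be isolated and lactonised separately with pyridinium p-toluenesulfonate and 4 Å sieves in warm toluene to the 8-trimethylsilyl lactone F2. Ipso-protodesilylation at C8, the most electron-rich position of ring A (between O1 and O7), with CF3CO2H in CH2Cl2 at 0 °C then leads to 29.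

**Step 10.** Competing attack of the organometallic on the methyl ester, incomplete halogen–metal exchange or transmetalation, and over-hydrolysis during the acid phase would all erode the outcome.

The fallback sets out from 9, 14 and 19, bypasses 12 and returns at 18. It replaces carbonyl addition by a keteniminium–alkyne [2+2] cycloaddition, so no carbanion ever meets the ester.

- Acid chloride 9 and pyrrolidine (2 equiv, CH2Cl2, 0 °C) give the pyrrolidine amide F3.
- Sonogashira coupling of 14 with 19 [PdCl2(PPh3)2, CuI, Et3N] gives the silyl enyne F4, and K2CO3 in MeOH frees the terminal enyne F5.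
- Activation of F3 with Tf2O and 2,4,6-collidine in 1,2-dichloroethane generates the keteniminium triflate F6.
- The terminal carbon of F5 attacks the central carbon of F6, so charge develops on the internal alkyne carbon next to the styryl group, and closure gives the cyclobuteniminium triflate F7.
- Hydrolysis with aqueous NaHCO3 gives 18 with the styryl group on C3 and the side chain on C4.

**Step 5.** Discrimination between the enantiotopic carbonyl groups may be incomplete for a 3-aryl substrate, or its sense may be opposite to the one assumed.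

The fallback sets out from 6 and returns at 8. It replaces the alkaloid base by an enzyme acting on the diester. Fischer esterification (MeOH, cat. camphorsulfonic acid, reflux) converts 6 into the dimethyl glutarate F8. A hydrolase-catalysed desymmetrising hydrolysis then cleaves one enantiotopic ester (α-chymotrypsin or Candida antarctica lipase B, pH 7 phosphate buffer with a cosolvent). These enzymes are reported to favour the (R)-half-ester in the 3-arylglutarate series, which is 8.

**Further compounds**
F1 | step 13 | methyl (3R)-3-{2-hydroxy-6-[(E)-2-[3-methoxy-4-(triisopropylsilyloxy)phenyl]ethenyl]-4-(triisopropylsilyloxy)-3-(trimethylsilyl)phenyl}-3-[3-methoxy-4-(triisopropylsilyloxy)phenyl]propanoate | COC(=O)C[C@H](c1ccc(O[Si](C(C)C)(C(C)C)C(C)C)c(OC)c1)c1c(O)c([Si](C)(C)C)c(O[Si](C(C)C)(C(C)C)C(C)C)cc1/C=C/c1ccc(O[Si](C(C)C)(C(C)C)C(C)C)c(OC)c1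
F2 | step 13 | (4R)-4-[3-methoxy-4-(triisopropylsilyloxy)phenyl]-5-{(E)-2-[3-methoxy-4-(triisopropylsilyloxy)phenyl]ethenyl}-7-(triisopropylsilyloxy)-8-(trimethylsilyl)-3,4-dihydro-2H-chromen-2-one | COc1cc(/C=C/c2cc(O[Si](C(C)C)(C(C)C)C(C)C)c([Si](C)(C)C)c3c2[C@@H](c2ccc(O[Si](C(C)C)(C(C)C)C(C)C)c(OC)c2)CC(=O)O3)ccc1O[Si](C(C)C)(C(C)C)C(C)C
F3 | step 10 | methyl (3R)-3-[3-methoxy-4-(triisopropylsilyloxy)phenyl]-5-oxo-5-(pyrrolidin-1-yl)pentanoate | COC(=O)C[C@H](c1ccc(O[Si](C(C)C)(C(C)C)C(C)C)c(OC)c1)CC(=O)N1CCCC1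
F4 | step 10 | (E)-triisopropyl{2-methoxy-4-[4-(trimethylsilyl)but-1-en-3-yn-1-yl]phenoxy}silane | COc1cc(/C=C/C#C[Si](C)(C)C)ccc1O[Si](C(C)C)(C(C)C)C(C)C
F5 | step 10 | (E)-[4-(but-1-en-3-yn-1-yl)-2-methoxyphenoxy]triisopropylsilane | COc1cc(/C=C/C#C)ccc1O[Si](C(C)C)(C(C)C)C(C)C
F6 | step 10 | 1-{(3S)-5-methoxy-3-[3-methoxy-4-(triisopropylsilyloxy)phenyl]-5-oxopent-1-en-1-ylidene}pyrrolidinium triflate | COC(=O)C[C@H](c1ccc(O[Si](C(C)C)(C(C)C)C(C)C)c(OC)c1)C=C=[N+]1CCCC1.[O-]S(=O)(=O)C(F)(F)F
F7 | step 10 | 1-{4-[(1S)-3-methoxy-1-[3-methoxy-4-(triisopropylsilyloxy)phenyl]-3-oxopropyl]-3-[(E)-2-[3-methoxy-4-(triisopropylsilyloxy)phenyl]ethenyl]cyclobut-2-en-1-ylidene}pyrrolidinium triflate | COC(=O)C[C@H](c1ccc(O[Si](C(C)C)(C(C)C)C(C)C)c(OC)c1)C1C(=[N+]2CCCC2)C=C1/C=C/c1ccc(O[Si](C(C)C)(C(C)C)C(C)C)c(OC)c1.[O-]S(=O)(=O)C(F)(F)F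
F8 | step 5 | dimethyl 3-[3-methoxy-4-(triisopropylsilyloxy)phenyl]pentanedioate | COC(=O)CC(CC(=O)OC)c1ccc(O[Si](C(C)C)(C(C)C)C(C)C)c(OC)c1
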